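Bare free catalyst, facing partner as charged, lasts 32.5 s on average, less than the 40 s of the summer flask, so we ask what the loading buys before it dies.

    starting material + free catalyst → free catalyst + open intermediate (k1 = 640 M⁻¹ s⁻¹)
    partner + free catalyst → spent catalyst (k2 = 0.56 M⁻¹ s⁻¹)
    partner + catalyst intermediate → free catalyst + product (k3 = 200 M⁻¹ s⁻¹)
    free catalyst + open intermediate ⇌ catalyst intermediate (K4 = 27 M⁻¹, k4 = 22000 M⁻¹ s⁻¹)

the same everywhere: partner 1.10 equiv; free catalyst 0.5 mol%

| flask | starting material | remark | time |
|---|---|---|---|
| midnight | 0.050 M | one stirred flow tank at steady state, fed with the mixture as stated, mean residence time 400 s |  |
| summer | 0.050 M | everything together in a closed stirred flask, run for 40 s | 40 s |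
| noon | 0.050 M | one stirred flow tank at steady state, fed with the mixture as stated, mean residence time 40 s |  |
| dawn | 0.050 M (fed, over 32.0 s) | all but starting material at the start; starting material goes in evenly over 32.0 s, the run ends at 40 s | 40 s |

1. the set-up with the highest amount of product at the outlet or at the end, in percent of the starting material put in ("none" if the first two lie within 2 percentage points) (midnight / summer / noon / dawn / none)
2. amount of product at the outlet or at the end, in percent of the starting material put in, midnight
3. amount of product at the outlet or at the end, in percent of the starting material put in, summer
4. amount of product at the outlet or at the end, in percent of the starting material put in, noon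
5. amount of product at the outlet or at the end, in percent of the starting material put in, dawn

- the stated concentrations are those of everything mixed, before any reaction; amounts are the same in each set-up
- the feed brings no volume worth counting
- run time (summer): 40 s

Follow one catalyst. Catalyst intermediate falls back to free catalyst at 815 s⁻¹ but goes on to product at 11.0 s⁻¹ at most, so the binding step stays near equilibrium. Product made per catalyst killed is then the ratio of the two partner rate constants times the binding constant times open intermediate; partner cancels. This is the partition ratio of a suicide inactivation. Writing x for open intermediate and y for product as fractions of the charge, and σ for the spent fraction of the loading, we get dy = B·x·dσ. The budget B, 2.41, is the product, as a fraction of the charge, that the whole loading buys in dying if the whole charge stood open throughout; it is a yardstick and not a yield.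

Take the summer flask between two extremes. Opening takes a mean 6.25 s with the loading free, leaving 33.8 s of working time. Over it we take x = 0.5 and mean partner at 0.850 of the charge. Live catalyst then sits 40.3% of the time as catalyst intermediate. Undying catalyst would give 57.8%, and catalyst dying at the bare rate 39.7%. Catalyst intermediate does not meet partner in the dying step, so we place the summer flask between these two and, with the dying rate cut by the bound share, reckon 45.9%.

In a tank x stands still, so y = B·x·σ directly. Taking partner at 0.600 of the charge and the same bound share, we reckon that dying against washout spends 80.0% of the loading at midnight and 28.6% at noon. Open intermediate and product share what has opened, catalyst intermediate holding at most 0.5 mol% of the charge, and surviving unbound catalyst opens starting material against washout; that gives 58.2% at midnight and 29.9% at noon. For dawn, whose dose arrives a mean 16.0 s late, we take undying catalyst over the working time shortened by that delay and expect less than 30.4%. Our winner is midnight.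

The forecast named midnight, with 59% there, 46% for summer, 33.5% for noon and 25% for dawn, and it put dawn last with the words “slow dosing leaves the catalyst mostly free and exposed to partner early on”.

The simulation gives midnight as best, at 59.2%, then summer 46.2%, noon 33.6% and dawn 23.7%. At the midnight outlet, 30.9% of the charge still stands as open intermediate. Putting that reading and the product into y = B·x·σ with the budget of 2.41 gives the spent fraction of the loading at the midnight outlet as 79.5%.

Its constants stand for no real mixture; the result is computed.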